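Each flask held 28.6 substrate per catalyst, so full conversion needed that many turnovers, and I counted how many the coupling partner's life allowed.

| setting | Saturday's | Sunday's | Thursday's | Monday's |
|---|---|---|---|---|
| substrate | 0.014 M | 0.014 M | 0.014 M | 0.014 M |
| coupling partner | 0.0200 M | 0.0300 M | 0.0500 M | 0.0800 M |
| free catalyst | 0.49 mM | 0.49 mM | 0.49 mM | 0.49 mM |
| time | 5.0 h | 5.0 h | 5.0 h | 5.0 h |
    coupling partner + free catalyst ⇌ catalyst intermediate A (K1 = 20 L mol⁻¹, k1 = 48.4 L mol⁻¹ min⁻¹)
    catalyst intermediate A → catalyst intermediate B (k2 = 0.0700 min⁻¹)
    substrate + catalyst intermediate B ⇌ catalyst intermediate C (K3 = 1630 L mol⁻¹, k3 = 32.2 L mol⁻¹ min⁻¹)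
    catalyst intermediate C → free catalyst + product (k4 = 0.422 min⁻¹)
    2 coupling partner → homo dimer (k5 = 0.567 L mol⁻¹ min⁻¹)
    free catalyst + product ⇌ idle complex (K6 = 169 L mol⁻¹, k6 = 38.6 L mol⁻¹ min⁻¹)
- product is meant together with its idle complex
- where a step has two of a species, its rate is k times that concentration squared, and two are used at each turn
- "hardly changes" means that all values lie within two and a half points (for a concentration: within two and a half percent of the largest)
- run time (Saturday's): 5.0 h
* amount of product at the end, in percent of the substrate charged for Saturday's, Sunday's, Thursday's, Monday's, in this order
* how that number moves from the first to the last of them (falls all the way / hardly changes / falls, then rises / rises, then falls / rises all the way)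

I ranked the time scales from the shortest up. Catalyst intermediate A fell back to coupling partner and free catalyst with a half-life of 0.286 min, so I took it as equilibrated. On Saturday's charges, catalyst intermediate B met substrate with a forward half-life of 1.5 min, and catalyst intermediate C released product in 1.6 min. The step from A to B took 9.90 min, slower than those, so I treated it as the rate-limiting step, with B and C kept small. Dimerisation came next, with a first half-life of 44.1 min on Saturday's and 11.0 min on Monday's, both shorter than the run.

The partner therefore decayed by second-order dimerisation while each catalyst turned over at a rate set by its equilibrium share as A. Integrating that rate gave the turnover budget: the A-to-B constant times the equilibrium constant of A, over twice the dimerisation constant, 1.23 turnovers, multiplied by a logarithm of the charge and time. The budget was 2.18 turnovers on Saturday's and 3.01 on Monday's. Free product bound free catalyst with a forward half-life of 0.61 h at the charged catalyst, shorter than the run. I therefore took the rate as slowed by one plus the idle-complex equilibrium constant times the product made so far, a factor that grows from one as product appears. Integrated, this set each budget equal to the product times one plus 0.5 of that equilibrium constant times the product. Solving for the product gave 7.05% of the substrate on Saturday's and 9.48% on Monday's, a rise of 2.4 percentage points.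

The forecast gave 6.4%, 7.2%, 8% and 8.6%, and called the shape hardly changes: “the total spread of about 2.2 points is inside the 2.5-point band”. Its figure for Saturday's was lower than mine, and so was its figure for Monday's.

The simulation gave 6.51%, 7.30%, 8.15% and 8.77%, and the shape hardly changes.

Saturday's product amounted to 1.86 turnovers against a budget of 2.18. Thursday's, which I had not reckoned, has a budget of 2.78 turnovers; the same idle-complex correction gives 8.81% of the substrate, against 8.15% in the flask. Monday's product stayed low because dimerisation of the coupling partner and the undoing of catalyst intermediate A acted together: Monday's gave 8.77%, against 32.0% without dimerisation and 38.6% without the undoing.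

The numbers of this flask are those of an exercise; the rest is arithmetic.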